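## Retrosynthetic overview
1. Target ⇒ its 12‑O‑methyl ether ⇒ Diels–Alder addition of β‑myrcene across the tetrasubstituted C8=C9 bond of a 6‑5‑6 methoxyquinone aldehyde. The cyclohexene ring is formed last, and C8 and C9 are set together.
2. Quinone aldehyde ⇒ Δ6‑11,12,14‑trimethoxyabietatriene, by an oxidative 1,2‑shift that contracts ring B from six to five members (C7 formyl centre), telescoped with arene → quinone oxidation.
3. Δ6‑abietatriene ⇒ saturated abietatriene ⇒ acyclic homogeranylarene, by an enantioselective proton‑initiated polyene bicyclisation. Rings A and B form in one step, setting C5 and C10.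
4. Homogeranylarene ⇒ benzylic Grignard reagent + geranyl chloride. Arene ⇒ 1,2,4‑trimethoxybenzene + acetone + formaldehyde.
5. Ring order: C (bought) → A and six‑membered B together → B contracted to five → cyclohexene ring.

Assumption: abietane numbering is used (after contraction the ring‑B methine is C7 and the formyl carbon C6), and the (R)‑binaphthol–SnCl4 acid is taken to give the normal 5α‑H/10β‑CH3 series as it does with simpler homogeranylarenes; otherwise its (S)‑antipode is used.

## Route

Step 1
Reactants: 1 1,2,4‑trimethoxybenzene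
Product: 4 3‑isopropyl‑1,2,4‑trimethoxybenzene, via aryllithium 2 (not isolated), via tertiary carbinol 3 (not isolated)
Conditions: n‑BuLi, THF, 0 °C→rt; acetone, −78 °C→rt; concentrate; Et3SiH, CF3CO2H, CH2Cl2, 0 °C→rt
Reagents that add atoms: acetone, CC(C)=O; n‑butyllithium, [Li]CCCC (its lithium stays only in 2)
Why: Directed ortho‑metalation occurs at C3, the only position flanked by two methoxy groups, 1,2‑addition to acetone gives the cumyl‑type alcohol, and ionic hydrogenation of its methoxy‑stabilised tertiary benzylic cation installs the isopropyl group without creating a stereocentre.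

Step 2
Reactants: 4 3‑isopropyl‑1,2,4‑trimethoxybenzene
Product: 5 1‑(chloromethyl)‑3‑isopropyl‑2,4,5‑trimethoxybenzene
Conditions: (CH2O)n, HCl (4 M in dioxane), AcOH, 0 °C→rt; used crude
Reagents that add atoms: formaldehyde (from paraformaldehyde), C=O; hydrogen chloride, Cl
Why: Blanc chloromethylation, an electrophilic aromatic substitution, goes to C5 (ortho to the 4‑OMe and para to the 2‑OMe), the site at which 3‑alkyl‑1,2,4‑trimethoxybenzenes are also formylated, and leaves the future C9–H free.

Step 3
Reactants: 5 1‑(chloromethyl)‑3‑isopropyl‑2,4,5‑trimethoxybenzene; 6 geranyl chloride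
Product: 8 1‑[(3E)‑4,8‑dimethylnona‑3,7‑dien‑1‑yl]‑3‑isopropyl‑2,4,5‑trimethoxybenzene, via benzylmagnesium chloride 7 (not isolated)
Conditions: Mg (excess), THF, 0 °C, slow addition of 5; then 6, Li2CuCl4 (3 mol %), −20 °C→rt
Reagents that add atoms: magnesium, [Mg] (held only in 7)
Why: High‑dilution Grignard formation limits Wurtz dimerisation, and the copper‑catalysed Kochi‑type sp3–sp3 coupling substitutes the primary allylic carbon directly (SN2, because the γ‑carbon is fully substituted) with retention of the E alkene.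

Step 4
Reactants: 8 1‑[(3E)‑4,8‑dimethylnona‑3,7‑dien‑1‑yl]‑3‑isopropyl‑2,4,5‑trimethoxybenzene
Product: 10 (5S,10S)‑11,12,14‑trimethoxyabieta‑8,11,13‑triene, via monocyclic alkene 9 (not isolated)
Conditions: (R)‑2‑hydroxy‑2'‑(2‑fluorobenzyloxy)‑1,1'‑binaphthyl·SnCl4 (1 equiv, ligand recovered), toluene, −78 °C, 48 h; then CF3CO2H, SnCl4, i‑PrNO2, −78 °C; recrystallise to raise ee
Reagents that add atoms: none
Why: In this enantioselective proton‑initiated polyene cyclisation by a Lewis‑acid‑assisted chiral Brønsted acid, face‑selective protonation of the terminal isopropylidene sets the absolute sense, the chair–chair Stork–Eschenmoser anti addition across the E alkene gives trans 5α‑H/10β‑CH3, Friedel–Crafts termination uses the only free ring position (ortho to the 11‑OMe), and the achiral acid charge closes ring B of any monocyclic material under control of C5.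

Step 5
Reactants: 10 (5S,10S)‑11,12,14‑trimethoxyabieta‑8,11,13‑triene
Product: 11 (5S,10S)‑11,12,14‑trimethoxyabieta‑6,8,11,13‑tetraene
Conditions: DDQ (1.2 equiv), dry 1,4‑dioxane, rt→60 °C
Reagents that add atoms: none
Why: In this DDQ dehydrogenation, hydride is abstracted from C7, whose cation is stabilised by the ortho 14‑OMe and para 12‑OMe (the isopropyl methine cannot become coplanar with the ring), and loss of H6 gives the styrene while C5 and C10 stay untouched.

Step 6
Reactants: 11 (5S,10S)‑11,12,14‑trimethoxyabieta‑6,8,11,13‑tetraene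
Product: 13 12‑methoxy‑11,14‑dioxo‑5(6→7)abeo‑abieta‑8,12‑dien‑6‑al (5α‑H; 7α‑CHO; 10β‑CH3), via dimethyl acetal 12 (not isolated)
Conditions: PhI(OH)OTs (1.1 equiv), MeOH, −10 °C→rt; concentrate; (NH4)2Ce(NO3)6 (2.5 equiv), MeCN–H2O 2:1, 0 °C→rt
Reagents that add atoms: methanol, CO (the two acetal methoxy groups of 12); water, O (formyl oxygen and both quinone oxygens of 13)
Why: This Koser‑type oxidative 1,2‑aryl migration (trivalent‑iodine ring contraction of a 1,2‑dihydronaphthalene) is the laboratory counterpart of the presumed 6,7‑oxygenation/pinacol‑type contraction and gives the same skeleton: the iodane adds to C6 from the α face (the β face is shielded by the axial C19 and C20 methyls), methanol caps the C7 benzylic cation, the equatorial C6–iodine bond lies antiperiplanar to the C7–C8 ring bond so that aryl carbon C8 migrates with inversion and places the acetal carbon α and pseudo‑equatorial (cis to H5, also the thermodynamic epimer), and tetravalent cerium then carries out the standard oxidative demethylation of the para 11,14‑dimethoxy pair while its acidic aqueous medium hydrolyses the acetal.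

Step 7
Reactants: 13 12‑methoxy‑11,14‑dioxo‑5(6→7)abeo‑abieta‑8,12‑dien‑6‑al; 14 β‑myrcene
Product: 15 12‑O‑methyl ether of the target (cyclohexene ring cis‑fused on the α face of C8–C9; myrcene C1 on C9; myrcene C4 on C8)
Conditions: 14 (10 equiv, distilled), Er(fod)3 (0.5 equiv; fod = 6,6,7,7,8,8,8‑heptafluoro‑2,2‑dimethyloctane‑3,5‑dionate), BHT, toluene (1 M), 60 °C, 48–72 h; regioisomers separated on silica
Reagents that add atoms: none
Why: In this lanthanide‑promoted Diels–Alder reaction only C8=C9 is a competent dienophile (C12=C13 is deactivated by OMe), the diene approaches the α face anti to the axial C20 methyl so both quaternary centres C8 and C9 are set at once, erbium bound to the more basic vinylogous‑ester carbonyl C14=O (helped by the neighbouring formyl oxygen) makes C9 the electrophilic terminus so the nucleophilic C1 of myrcene bonds there ("para" to C14=O) with the side chain lying over the OMe flank rather than the isopropyl flank, and the O‑methyl group also blocks the [5+2] mode of free hydroxyquinones.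

Step 8
Reactants: 15 12‑O‑methyl ether of the target
Product: 16 target CNP0239256.1
Conditions: LiI (5 equiv), EtOAc, reflux, dark, N2; 0.5 M HCl work‑up
Reagents that add atoms: none
Why: Iodide performs an SN2 dealkylation of the vinylogous methyl ester, expelling the stabilised lithium diosphenolate under neutral conditions that leave the epimerisable C7 formyl centre, both trisubstituted alkenes and all quaternary centres untouched.

## Compound list
1 | 1,2,4‑trimethoxybenzene | COc1ccc(OC)c(OC)c1 | starting material
2 | 2,3,6‑trimethoxyphenyllithium (lithium at C3 of 1; not isolated) | COc1ccc(OC)c(OC)c1[Li] | intermediate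
3 | 2‑(2,3,6‑trimethoxyphenyl)propan‑2‑ol (formed as its lithium alkoxide; not isolated) | COc1ccc(OC)c(OC)c1C(C)(C)O | intermediate
4 | 3‑isopropyl‑1,2,4‑trimethoxybenzene | COc1ccc(OC)c(OC)c1C(C)C | intermediate
5 | 1‑(chloromethyl)‑3‑isopropyl‑2,4,5‑trimethoxybenzene | COc1c(CCl)cc(OC)c(OC)c1C(C)C | intermediate
6 | geranyl chloride, (2E)‑1‑chloro‑3,7‑dimethylocta‑2,6‑diene | ClC/C=C(\C)CCC=C(C)C | starting material
7 | (3‑isopropyl‑2,4,5‑trimethoxybenzyl)magnesium chloride (not isolated) | COc1c(C[Mg]Cl)cc(OC)c(OC)c1C(C)C | intermediate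
8 | 1‑[(3E)‑4,8‑dimethylnona‑3,7‑dien‑1‑yl]‑3‑isopropyl‑2,4,5‑trimethoxybenzene | COc1c(CC/C=C(\C)CCC=C(C)C)cc(OC)c(OC)c1C(C)C | intermediate
9 | 1‑{2‑[(1S)‑2,2‑dimethyl‑6‑methylidenecyclohexyl]ethyl}‑3‑isopropyl‑2,4,5‑trimethoxybenzene (ring A closed, C5 as in 10; not isolated) | C=C1CCCC(C)(C)[C@@H]1CCc1cc(OC)c(OC)c(C(C)C)c1OC | intermediate
10 | (5S,10S)‑11,12,14‑trimethoxyabieta‑8,11,13‑triene (5α‑H, 10β‑CH3) | CC(C)c1c(OC)c2c(c(OC)c1OC)[C@@]1(C)CCCC(C)(C)[C@@H]1CC2 | intermediate
11 | (5S,10S)‑11,12,14‑trimethoxyabieta‑6,8,11,13‑tetraene | CC(C)c1c(OC)c2c(c(OC)c1OC)[C@@]1(C)CCCC(C)(C)[C@@H]1C=C2 | intermediate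
12 | 11,12,14‑trimethoxy‑5(6→7)abeo‑abieta‑8,11,13‑trien‑6‑al dimethyl acetal (7α‑CH(OMe)2, 5α‑H, 10β‑CH3; not isolated) | CC(C)c1c(OC)c2c(c(OC)c1OC)[C@@]1(C)CCCC(C)(C)[C@@H]1[C@H]2C(OC)OC | intermediate
13 | 12‑methoxy‑11,14‑dioxo‑5(6→7)abeo‑abieta‑8,12‑dien‑6‑al (7α‑CHO, 5α‑H, 10β‑CH3) | COC1=C(C(C)C)C(=O)C2=C(C1=O)[C@@]1(C)CCCC(C)(C)[C@@H]1[C@H]2C=O | intermediate
14 | β‑myrcene, 7‑methyl‑3‑methylideneocta‑1,6‑diene | C=CC(=C)CCC=C(C)C | starting material
15 | 12‑O‑methyl ether of the target (new ring on the α face, 7α‑CHO, 5α‑H, 10β‑CH3) | CC(C)=CCCC1=CC[C@@]23C(=O)C(C(C)C)=C(OC)C(=O)[C@]2(C1)[C@@]1(C)CCCC(C)(C)[C@@H]1[C@H]3C=O | intermediate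
16 | CNP0239256.1, the 8α,9α myrcene [4+2] adduct of 12‑hydroxy‑11,14‑dioxo‑5(6→7)abeo‑abieta‑8,12‑dien‑6‑al | CC(C)=CCCC1=CC[C@@]23C(=O)C(C(C)C)=C(O)C(=O)[C@]2(C1)[C@@]1(C)CCCC(C)(C)[C@@H]1[C@H]3C=O | target

## Step count and risks
Total steps: 8. Longest linear sequence: 8 (1 → 16; compounds 6 and 14 are bought).

**Step 7 is the most exposed.**
- The dienophile is tetrasubstituted.
- Its metal‑free polarisation (C11=O is the stronger acceptor) favours the other regioisomer.
- Compound 13 can tautomerise to a hydroquinone enal.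
- Too strong a Lewis acid would drive a carbonyl‑ene closure of the formyl group onto the new ring alkene.

The fallback sets out from 13. BCl3 (CH2Cl2, −78 °C, chelation to the C11 carbonyl) removes the methyl group first and gives the free hydroxyquinone aldehyde F1. The cycloaddition is then run without any metal on this internally hydrogen‑bonded quinone, as in the presumed biogenesis, in neat 14 at 12 kbar and room temperature. Regiocontrol then rests only on the clash between the myrcene side chain and the isopropyl group. The fallback returns to the route directly at 16, so 15 and step 8 drop out.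

**Step 6 is second.**
- The iodane may give the 6,7‑dimethoxy addition product instead of the aryl shift.
- It may also attack the electron‑rich ring.

The fallback sets out from 11 and separates the events. NBS in aqueous THF adds bromine to C6 from the α face and water to C7, giving the 6α‑bromo‑7β‑hydroxy bromohydrin F2; either C7 epimer serves. AgBF4 with a hindered pyridine in CH2Cl2 at −40 °C then triggers a halohydrin semipinacol shift of C8, antiperiplanar to the equatorial bromide, to give the trimethoxyarene aldehyde F3. This is purified and oxidised with (NH4)2Ce(NO3)6 in aqueous MeCN, returning to the route at 13.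

**Step 4 is third.**
- The three basic methoxy groups may sequester SnCl4.
- The hindered terminator may erode conversion or ee.

The fallback sets out from 8 and changes the initiating electrophile. N‑iodosuccinimide activated by a stoichiometric binaphthol‑derived chiral phosphoramidite (toluene, −40 °C, then ClSO3H, i‑PrNO2, −78 °C) effects an enantioselective iodonium‑initiated bicyclisation to the 3β‑iodo‑11,12,14‑trimethoxyabietatriene F4. Radical deiodination (Bu3SnH, AIBN, toluene, 80 °C) returns to the route at 10.

## Further compounds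
F1 | step 7 | 12‑hydroxy‑11,14‑dioxo‑5(6→7)abeo‑abieta‑8,12‑dien‑6‑al (7α‑CHO, 5α‑H, 10β‑CH3) | OC1=C(C(C)C)C(=O)C2=C(C1=O)[C@@]1(C)CCCC(C)(C)[C@@H]1[C@H]2C=O
F2 | step 6 | 6α‑bromo‑11,12,14‑trimethoxyabieta‑8,11,13‑trien‑7β‑ol | CC(C)c1c(OC)c2c(c(OC)c1OC)[C@@]1(C)CCCC(C)(C)[C@@H]1[C@@H](Br)[C@@H]2O
F3 | step 6 | 11,12,14‑trimethoxy‑5(6→7)abeo‑abieta‑8,11,13‑trien‑6‑al (7α‑CHO) | CC(C)c1c(OC)c2c(c(OC)c1OC)[C@@]1(C)CCCC(C)(C)[C@@H]1[C@H]2C=O
F4 | step 4 | 3β‑iodo‑11,12,14‑trimethoxyabieta‑8,11,13‑triene | CC(C)c1c(OC)c2c(c(OC)c1OC)[C@@]1(C)CC[C@H](I)C(C)(C)[C@@H]1CC2
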